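**Strategy.** Germacrane numbering: ring C1–C10 (C1 OAc, C10 CHMe, C9 CH2, C8 methacrylate carbinol), butenolide C6–O–C12(=O)–C11=C7, epoxide C4–C5. Everything rests on the 1,4-relationship of the C1 oxygen and C8 across C9–C10: the five atoms O–C1–C10–C9–C8 are drawn into a temporary γ-lactone ring that is absent from the target. Its precursor is an acyclic diazoacetate of an oct-6-en-3-ol whose ethyl branch is C10–C14. A dirhodium carbenoid at C9 inserts into a C10–H bond, closing the lactone, forming C9–C10, setting C10 cis to C2 and placing C8 at the carbonyl level. The lactone C–O bond is later cleaved and the ten-membered ring closed at C7–C8 (Nozaki–Hiyama–Kishi).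

Key step: step 5

Remark: each chiral catalyst is named as the antipode assumed to give the configuration drawn; should its sense be the opposite, its enantiomer is used.

Step 1
Reactants: 1 geraniol
Product: 2 geranyl TBS ether
Conditions: TBSCl, imidazole, DMF, 0 °C to rt
Reagents that add atoms: tert-butyldimethylsilyl chloride, CC(C)(C)[Si](C)(C)Cl
Why: Imidazole-promoted O-silylation of the primary allylic alcohol (silyl ether protection); no stereocentre is involved.

Step 2
Reactants: 2 geranyl TBS ether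
Product: 4 (4E)-6-{[tert-butyl(dimethyl)silyl]oxy}-4-methylhex-4-enal, via racemic 6,7-epoxide 3 (not isolated)
Conditions: mCPBA, CH2Cl2, −20 to 0 °C; then H5IO6, THF/H2O, 0 °C
Reagents that add atoms: mCPBA, OOC(=O)c1cccc(Cl)c1
Why: Prilezhaev epoxidation takes the more electron-rich distal alkene (the proximal one is deactivated by the allylic oxygen) and periodic acid hydrolyses and cleaves the epoxide (Malaprade-type cleavage) to the C1 aldehyde; no stereocentre is formed.

Step 3
Reactants: 4 (4E)-6-{[tert-butyl(dimethyl)silyl]oxy}-4-methylhex-4-enal; 5 diethylzinc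
Product: 6 (3R,6E)-8-{[tert-butyl(dimethyl)silyl]oxy}-6-methyloct-6-en-3-ol
Conditions: Et2Zn, (+)-MIB (5 mol %), hexane/toluene, 0 °C; aq. NH4Cl
Reagents that add atoms: none
Why: Amino-alcohol-catalysed enantioselective addition of diethylzinc to an aldehyde (Noyori type): the chiral zinc aminoalkoxide delivers ethyl to one carbonyl face and sets C1 as 3R, the ethyl group being the future C10–C14 unit.

Step 4
Reactants: 6 (3R,6E)-8-{[tert-butyl(dimethyl)silyl]oxy}-6-methyloct-6-en-3-ol; 7 glyoxylic acid chloride p-toluenesulfonylhydrazone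
Product: 9 (3R,6E)-8-{[tert-butyl(dimethyl)silyl]oxy}-6-methyloct-6-en-3-yl diazoacetate, via tosylhydrazone ester 8 (not isolated)
Conditions: PhNMe2, CH2Cl2, 0 °C; then Et3N, 0 °C to rt
Reagents that add atoms: none
Why: House–Blankley diazoacetate synthesis: O-acylation by the acid chloride and triethylamine-induced loss of p-toluenesulfinate from the hydrazone (Bamford–Stevens-type elimination) give the diazo ester without touching C1.

Step 5
Reactants: 9 (3R,6E)-8-{[tert-butyl(dimethyl)silyl]oxy}-6-methyloct-6-en-3-yl diazoacetate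
Product: 10 (4S,5S)-5-[(3E)-5-{[tert-butyl(dimethyl)silyl]oxy}-3-methylpent-3-en-1-yl]-4-methyldihydrofuran-2(3H)-one
Conditions: Rh2(4S-MACIM)4 (1 mol %), CH2Cl2, reflux, 9 added over 10 h
Reagents that add atoms: none
Why: Loss of N2 from 9 at the dirhodium carboxamidate (divalent rhodium) gives an electrophilic carbenoid at C9 that inserts, through a concerted three-centre transition state with retention, into a C10–H bond of the ethyl branch; the closest known type is the Doyle intramolecular C–H insertion of secondary alkyl diazoacetates to γ-butyrolactones. The ring closed is the five-membered lactone O–C8–C9–C10–C1 (1,5-insertion through a five-membered transition state; the six-membered alternative at allylic C3 is disfavoured with carboxamidate ligands). C10 is the new stereocentre: the chiral ligand pocket selects one of the two diastereotopic C10–H bonds so that the C10 methyl and the C2 chain should end up cis (4S,5S), as expected for this catalyst class with 3-pentyl diazoacetate. The step needs site selectivity between the two 1,5-related methylenes (C10 of the ethyl arm and C2 of the chain); this is secured by matching the catalyst antipode to the 3R carbinol so that the ethyl arm takes the place of the preferred enantiotopic arm. It also needs chemoselectivity over cyclopropanation of the remote C4=C5 alkene (seven-membered ring) and over carbene dimerisation (slow addition).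

Step 6
Reactants: 10 (4S,5S)-5-[(3E)-5-{[tert-butyl(dimethyl)silyl]oxy}-3-methylpent-3-en-1-yl]-4-methyldihydrofuran-2(3H)-one
Product: 12 (3S,4S,7E)-9-{[tert-butyl(dimethyl)silyl]oxy}-1-[methoxy(methyl)amino]-3,7-dimethyl-1-oxonon-7-en-4-yl acetate, via hydroxy Weinreb amide 11 (not isolated)
Conditions: MeNHOMe·HCl, iPrMgCl, THF, −20 °C; then Ac2O, DMAP, −20 °C to rt
Reagents that add atoms: N,O-dimethylhydroxylamine hydrochloride, CNOC.Cl; acetic anhydride, CC(=O)OC(C)=O
Why: Weinreb aminolysis of the γ-lactone by the chloromagnesium amide cleaves the temporary C8–O bond, and the released C1 magnesium alkoxide is O-acetylated in the same flask before it can relactonise; no stereocentre is touched.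

Step 7
Reactants: 12 (3S,4S,7E)-9-{[tert-butyl(dimethyl)silyl]oxy}-1-[methoxy(methyl)amino]-3,7-dimethyl-1-oxonon-7-en-4-yl acetate
Product: 13 (3S,4S,7E)-9-hydroxy-1-[methoxy(methyl)amino]-3,7-dimethyl-1-oxonon-7-en-4-yl acetate
Conditions: HF·pyridine, pyridine, THF, 0 °C to rt
Reagents that add atoms: none
Why: Fluoride-mediated desilylation of the primary TBS ether; acetate and Weinreb amide are inert to buffered HF·pyridine.

Step 8
Reactants: 13 (3S,4S,7E)-9-hydroxy-1-[methoxy(methyl)amino]-3,7-dimethyl-1-oxonon-7-en-4-yl acetate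
Product: 14 (3S,4S,7E)-1-[methoxy(methyl)amino]-3,7-dimethyl-1,9-dioxonon-7-en-4-yl acetate
Conditions: MnO2, CH2Cl2, rt
Reagents that add atoms: none
Why: MnO2 oxidises only the allylic alcohol to the (E)-enal (C6 aldehyde) without isomerisation; no stereocentre is formed.

Step 9
Reactants: 14 (3S,4S,7E)-1-[methoxy(methyl)amino]-3,7-dimethyl-1,9-dioxonon-7-en-4-yl acetate; 15 methyl propiolate
Product: 16 methyl (4R,5E,9S,10S)-9-acetoxy-4-hydroxy-12-[methoxy(methyl)amino]-6,10-dimethyl-12-oxododec-5-en-2-ynoate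
Conditions: Me2Zn, (S,S)-ProPhenol (10 mol %), Ph3P=O (20 mol %), toluene, 4 °C
Reagents that add atoms: none
Why: Trost zinc–ProPhenol asymmetric alkynylation: the dinuclear zinc catalyst adds the zinc acetylide of methyl propiolate 1,2 to the enal on one face and sets C6 (4R in 16) under catalyst control.

Step 10
Reactants: 16 methyl (4R,5E,9S,10S)-9-acetoxy-4-hydroxy-12-[methoxy(methyl)amino]-6,10-dimethyl-12-oxododec-5-en-2-ynoate; 17 formaldehyde
Product: 19 (3S,4S,7E)-8-[(2R)-4-(hydroxymethyl)-3-iodo-5-oxo-2,5-dihydrofuran-2-yl]-1-[methoxy(methyl)amino]-3,7-dimethyl-1-oxooct-7-en-4-yl acetate, via iodo-enoate diol 18 (not isolated)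
Conditions: MgI2, monomeric CH2O (from cracked paraformaldehyde), CH2Cl2, −20 °C to rt
Reagents that add atoms: magnesium iodide, [Mg+2].[I-].[I-]
Why: Halo-aldol (β-iodo Morita–Baylis–Hillman) reaction: iodide adds to C7 of the magnesium-activated ynoate and the allenolate is hydroxymethylated at C11 by formaldehyde; only the enoate isomer with the ester cis to the C6 hydroxyl can lactonise, and reversible iodide addition–elimination should interconvert the isomers so that the material funnels into the butenolide with C6 unchanged.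

Step 11
Reactants: 19 (3S,4S,7E)-8-[(2R)-4-(hydroxymethyl)-3-iodo-5-oxo-2,5-dihydrofuran-2-yl]-1-[methoxy(methyl)amino]-3,7-dimethyl-1-oxooct-7-en-4-yl acetate
Product: 20 (3S,4S,7E)-8-[(2R)-3-iodo-5-oxo-4-{[(triethylsilyl)oxy]methyl}-2,5-dihydrofuran-2-yl]-1-[methoxy(methyl)amino]-3,7-dimethyl-1-oxooct-7-en-4-yl acetate
Conditions: TESCl, imidazole, CH2Cl2, 0 °C
Reagents that add atoms: chlorotriethylsilane, CC[Si](CC)(CC)Cl
Why: Silyl ether formation on the primary C13 alcohol, which keeps it out of the later C8 acylation.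

Step 12
Reactants: 20 (3S,4S,7E)-8-[(2R)-3-iodo-5-oxo-4-{[(triethylsilyl)oxy]methyl}-2,5-dihydrofuran-2-yl]-1-[methoxy(methyl)amino]-3,7-dimethyl-1-oxooct-7-en-4-yl acetate
Product: 21 (3S,4S,7E)-8-[(2R)-3-iodo-5-oxo-4-{[(triethylsilyl)oxy]methyl}-2,5-dihydrofuran-2-yl]-3,7-dimethyl-1-oxooct-7-en-4-yl acetate
Conditions: Cp2Zr(H)Cl, THF, rt, 20 min
Reagents that add atoms: none
Why: Schwartz reagent hydrozirconates the tertiary (Weinreb) amide carbonyl to a stable zirconated hemiaminal that releases the C8 aldehyde on work-up, chemoselectively over acetate and lactone; no stereocentre is touched.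

Step 13
Reactants: 21 (3S,4S,7E)-8-[(2R)-3-iodo-5-oxo-4-{[(triethylsilyl)oxy]methyl}-2,5-dihydrofuran-2-yl]-3,7-dimethyl-1-oxooct-7-en-4-yl acetate
Product: 22 (1S,4E,6R,8S,10S)-1-acetoxy-8-hydroxy-13-[(triethylsilyl)oxy]germacra-4,7(11)-dien-12,6-olide
Conditions: CrCl2 (10 equiv), NiCl2 (2 mol %), DMSO, rt, 2 mM
Reagents that add atoms: none
Why: Nozaki–Hiyama–Kishi reaction: zerovalent nickel formed in situ inserts into the C7–I bond, transmetalation gives the trivalent alkenylchromium species, which adds to the C8 aldehyde and closes the ten-membered ring; the rigid (E)-alkene and butenolide restrict the ring so that the aldehyde is attacked with its oxygen turned outward, which should give 8S (a poor ratio is covered by the fallback).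

Step 14
Reactants: 22 (1S,4E,6R,8S,10S)-1-acetoxy-8-hydroxy-13-[(triethylsilyl)oxy]germacra-4,7(11)-dien-12,6-olide
Product: 23 (1S,4E,6R,8S,10S)-1-acetoxy-8-(methacryloyloxy)-13-[(triethylsilyl)oxy]germacra-4,7(11)-dien-12,6-olide
Conditions: methacrylic anhydride, DMAP (cat.), pyridine, CH2Cl2, 0 °C
Reagents that add atoms: methacrylic anhydride, CC(=C)C(=O)OC(=O)C(C)=C
Why: DMAP-catalysed acylation of the secondary C8 alcohol with retention.

Step 15
Reactants: 23 (1S,4E,6R,8S,10S)-1-acetoxy-8-(methacryloyloxy)-13-[(triethylsilyl)oxy]germacra-4,7(11)-dien-12,6-olide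
Product: 24 13-O-triethylsilylglaucolide L
Conditions: mCPBA, NaHCO3, CH2Cl2, 0 °C
Reagents that add atoms: mCPBA, OOC(=O)c1cccc(Cl)c1
Why: Prilezhaev epoxidation of the only electron-rich alkene (methacrylate and butenolide alkenes are electron-poor); with H6 eclipsing the C4 methyl (A1,3 strain) the ring carbons C7–C10 cover one alkene face and the peracid should attack the outer face syn to the C6 lactone oxygen, which gives the 4R,5R epoxide.

Step 16
Reactants: 24 13-O-triethylsilylglaucolide L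
Product: 25 glaucolide L
Conditions: HF·pyridine, pyridine, THF, 0 °C
Reagents that add atoms: none
Why: Buffered fluoride desilylation of the primary triethylsilyl ether frees the C13 alcohol; epoxide and both esters should tolerate HF·pyridine/pyridine at 0 °C.

**Compound list**

1 | geraniol, (2E)-3,7-dimethylocta-2,6-dien-1-ol | CC(C)=CCC/C(C)=C/CO | starting material
2 | geranyl TBS ether, tert-butyl{[(2E)-3,7-dimethylocta-2,6-dien-1-yl]oxy}dimethylsilane | CC(C)=CCC/C(C)=C/CO[Si](C)(C)C(C)(C)C | intermediate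
3 | racemic 6,7-epoxide of 2 (not isolated) | CC1(C)OC1CC/C(C)=C/CO[Si](C)(C)C(C)(C)C | intermediate
4 | (4E)-6-{[tert-butyl(dimethyl)silyl]oxy}-4-methylhex-4-enal | O=CCC/C(C)=C/CO[Si](C)(C)C(C)(C)C | intermediate
5 | diethylzinc | CC[Zn]CC | starting material
6 | (3R,6E)-8-{[tert-butyl(dimethyl)silyl]oxy}-6-methyloct-6-en-3-ol | CC[C@@H](O)CC/C(C)=C/CO[Si](C)(C)C(C)(C)C | intermediate
7 | glyoxylic acid chloride p-toluenesulfonylhydrazone | Cc1ccc(cc1)S(=O)(=O)NN=CC(Cl)=O | starting material
8 | (3R,6E)-8-{[tert-butyl(dimethyl)silyl]oxy}-6-methyloct-6-en-3-yl [2-(p-tolylsulfonyl)hydrazinylidene]acetate (not isolated) | Cc1ccc(cc1)S(=O)(=O)NN=CC(=O)O[C@H](CC)CC/C(C)=C/CO[Si](C)(C)C(C)(C)C | intermediate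
9 | (3R,6E)-8-{[tert-butyl(dimethyl)silyl]oxy}-6-methyloct-6-en-3-yl diazoacetate | [N-]=[N+]=CC(=O)O[C@H](CC)CC/C(C)=C/CO[Si](C)(C)C(C)(C)C | intermediate
10 | (4S,5S)-5-[(3E)-5-{[tert-butyl(dimethyl)silyl]oxy}-3-methylpent-3-en-1-yl]-4-methyldihydrofuran-2(3H)-one (cis-lactone: C8 carbonyl, C9 CH2, C10 CHMe, C1 CH–O) | O=C1C[C@H](C)[C@H](CC/C(C)=C/CO[Si](C)(C)C(C)(C)C)O1 | intermediate
11 | (3S,4S,7E)-9-{[tert-butyl(dimethyl)silyl]oxy}-4-hydroxy-N-methoxy-N,3,7-trimethylnon-7-enamide (not isolated) | CON(C)C(=O)C[C@H](C)[C@@H](O)CC/C(C)=C/CO[Si](C)(C)C(C)(C)C | intermediate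
12 | (3S,4S,7E)-9-{[tert-butyl(dimethyl)silyl]oxy}-1-[methoxy(methyl)amino]-3,7-dimethyl-1-oxonon-7-en-4-yl acetate | CON(C)C(=O)C[C@H](C)[C@@H](OC(C)=O)CC/C(C)=C/CO[Si](C)(C)C(C)(C)C | intermediate
13 | (3S,4S,7E)-9-hydroxy-1-[methoxy(methyl)amino]-3,7-dimethyl-1-oxonon-7-en-4-yl acetate | CON(C)C(=O)C[C@H](C)[C@@H](OC(C)=O)CC/C(C)=C/CO | intermediate
14 | (3S,4S,7E)-1-[methoxy(methyl)amino]-3,7-dimethyl-1,9-dioxonon-7-en-4-yl acetate | CON(C)C(=O)C[C@H](C)[C@@H](OC(C)=O)CC/C(C)=C/C=O | intermediate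
15 | methyl propiolate | C#CC(=O)OC | starting material
16 | methyl (4R,5E,9S,10S)-9-acetoxy-4-hydroxy-12-[methoxy(methyl)amino]-6,10-dimethyl-12-oxododec-5-en-2-ynoate | CON(C)C(=O)C[C@H](C)[C@@H](OC(C)=O)CC/C(C)=C/[C@@H](O)C#CC(=O)OC | intermediate
17 | formaldehyde | C=O | starting material
18 | methyl (2E,4R,5E,9S,10S)-9-acetoxy-4-hydroxy-2-(hydroxymethyl)-3-iodo-12-[methoxy(methyl)amino]-6,10-dimethyl-12-oxododeca-2,5-dienoate (not isolated) | CON(C)C(=O)C[C@H](C)[C@@H](OC(C)=O)CC/C(C)=C/[C@@H](O)/C(I)=C(/CO)C(=O)OC | intermediate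
19 | (3S,4S,7E)-8-[(2R)-4-(hydroxymethyl)-3-iodo-5-oxo-2,5-dihydrofuran-2-yl]-1-[methoxy(methyl)amino]-3,7-dimethyl-1-oxooct-7-en-4-yl acetate | CON(C)C(=O)C[C@H](C)[C@@H](OC(C)=O)CC/C(C)=C/[C@H]1OC(=O)C(CO)=C1I | intermediate
20 | (3S,4S,7E)-8-[(2R)-3-iodo-5-oxo-4-{[(triethylsilyl)oxy]methyl}-2,5-dihydrofuran-2-yl]-1-[methoxy(methyl)amino]-3,7-dimethyl-1-oxooct-7-en-4-yl acetate | CON(C)C(=O)C[C@H](C)[C@@H](OC(C)=O)CC/C(C)=C/[C@H]1OC(=O)C(CO[Si](CC)(CC)CC)=C1I | intermediate
21 | (3S,4S,7E)-8-[(2R)-3-iodo-5-oxo-4-{[(triethylsilyl)oxy]methyl}-2,5-dihydrofuran-2-yl]-3,7-dimethyl-1-oxooct-7-en-4-yl acetate | O=CC[C@H](C)[C@@H](OC(C)=O)CC/C(C)=C/[C@H]1OC(=O)C(CO[Si](CC)(CC)CC)=C1I | intermediate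
22 | (1S,4E,6R,8S,10S)-1-acetoxy-8-hydroxy-13-[(triethylsilyl)oxy]germacra-4,7(11)-dien-12,6-olide | O[C@H]1C[C@H](C)[C@@H](OC(C)=O)CC/C(C)=C/[C@H]2OC(=O)C(CO[Si](CC)(CC)CC)=C12 | intermediate
23 | (1S,4E,6R,8S,10S)-1-acetoxy-8-(methacryloyloxy)-13-[(triethylsilyl)oxy]germacra-4,7(11)-dien-12,6-olide | C=C(C)C(=O)O[C@H]1C[C@H](C)[C@@H](OC(C)=O)CC/C(C)=C/[C@H]2OC(=O)C(CO[Si](CC)(CC)CC)=C12 | intermediate
24 | 13-O-triethylsilylglaucolide L, (1S,4R,5R,6S,8S,10S)-1-acetoxy-4,5-epoxy-8-(methacryloyloxy)-13-[(triethylsilyl)oxy]germacr-7(11)-en-12,6-olide | C=C(C)C(=O)O[C@H]1C[C@H](C)[C@@H](OC(C)=O)CC[C@@]2(C)O[C@@H]2[C@H]2OC(=O)C(CO[Si](CC)(CC)CC)=C12 | intermediate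
25 | glaucolide L, (1S,4R,5R,6S,8S,10S)-1-acetoxy-4,5-epoxy-13-hydroxy-8-(methacryloyloxy)germacr-7(11)-en-12,6-olide | C=C(C)C(=O)O[C@H]1C[C@H](C)[C@@H](OC(C)=O)CC[C@@]2(C)O[C@@H]2[C@H]2OC(=O)C(CO)=C12 | target

**Total steps:** 16. **Longest linear sequence:** 16 steps (from geraniol).

**Steps most likely to fail**

1. Step 5 (key step). The carbenoid may insert into the C2–H bonds of the chain instead of the C10–H bonds of the ethyl arm, may close to the trans lactone, or may add to the C4=C5 alkene. The fallback keeps the temporary lactone but forms C9–C10 by metathesis; it sets out from 2 and returns at 10. Asymmetric Shi epoxidation of the distal alkene of 2 (ent-Shi ketone from L-fructose, Oxone, K2CO3 buffer) should give the (S)-epoxide F1. Et2Al(TMP) isomerises F1 to the isopropenyl carbinol F2 with the C1–O bond retained. Acryloyl chloride and Et3N give the acrylate F3. Ring-closing metathesis with the second-generation Grubbs catalyst (toluene, 80 °C) forms C9=C10 in the butenolide F4. Conjugate reduction with [(Ph3P)CuH]6 delivers hydride to C10 anti to the C1 side chain and should return the cis-lactone 10.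

2. Step 10. The Lewis acid may ionise the allylic and propargylic C6 carbinol, or the two enoate geometries may fail to funnel into the lactone. The fallback builds the same iodobutenolide through an allene; it sets out from 14 and returns at 20. ProPhenol alkynylation of 14 with triethyl(prop-2-yn-1-yloxy)silane under the enantiomeric catalyst should give the 9S carbinol F5. Methyl chloroformate and pyridine give the carbonate F6. Tsuji carbonylation (Pd(PPh3)4, zerovalent palladium, CO, MeOH) proceeds anti-SN2′ to the allenoate F7. Iodolactonisation (I2, NaHCO3, MeCN/H2O) puts iodine on C7, closes the C6–O bond with transfer of the allene axis to C6, and should give 20 directly.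

3. Step 13. The alkenylchromium species may add to the wrong face of the C8 aldehyde during the ring closure. The fallback uses the undesired epimer productively; it sets out from the 8R carbinol F8 and returns at 23. Mitsunobu esterification of F8 with methacrylic acid (PPh3, DIAD, THF, 0 °C) inverts C8 and installs the methacrylate in one operation, which should give 23.

Further compounds
F1 | step 5 | tert-butyl({(2E)-5-[(2S)-3,3-dimethyloxiran-2-yl]-3-methylpent-2-en-1-yl}oxy)dimethylsilane | CC1(C)O[C@H]1CC/C(C)=C/CO[Si](C)(C)C(C)(C)C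
F2 | step 5 | (3S,6E)-8-{[tert-butyl(dimethyl)silyl]oxy}-2,6-dimethylocta-1,6-dien-3-ol | C=C(C)[C@@H](O)CC/C(C)=C/CO[Si](C)(C)C(C)(C)C
F3 | step 5 | (3S,6E)-8-{[tert-butyl(dimethyl)silyl]oxy}-2,6-dimethylocta-1,6-dien-3-yl acrylate | C=CC(=O)O[C@H](C(C)=C)CC/C(C)=C/CO[Si](C)(C)C(C)(C)C
F4 | step 5 | (5S)-5-[(3E)-5-{[tert-butyl(dimethyl)silyl]oxy}-3-methylpent-3-en-1-yl]-4-methylfuran-2(5H)-one | O=C1C=C(C)[C@H](CC/C(C)=C/CO[Si](C)(C)C(C)(C)C)O1
F5 | step 10 | (3S,4S,7E,9S)-9-hydroxy-1-[methoxy(methyl)amino]-3,7-dimethyl-1-oxo-12-[(triethylsilyl)oxy]dodec-7-en-10-yn-4-yl acetate | CON(C)C(=O)C[C@H](C)[C@@H](OC(C)=O)CC/C(C)=C/[C@H](O)C#CCO[Si](CC)(CC)CC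
F6 | step 10 | (3S,4S,7E,9S)-9-[(methoxycarbonyl)oxy]-1-[methoxy(methyl)amino]-3,7-dimethyl-1-oxo-12-[(triethylsilyl)oxy]dodec-7-en-10-yn-4-yl acetate | CON(C)C(=O)C[C@H](C)[C@@H](OC(C)=O)CC/C(C)=C/[C@H](OC(=O)OC)C#CCO[Si](CC)(CC)CC
F7 | step 10 | methyl (5E,9S,10S)-9-acetoxy-12-[methoxy(methyl)amino]-6,10-dimethyl-12-oxo-2-{[(triethylsilyl)oxy]methyl}dodeca-2,3,5-trienoate (allene axis as in the SMILES) | CON(C)C(=O)C[C@H](C)[C@@H](OC(C)=O)CC/C(C)=C/C([H])=[C@]=C(CO[Si](CC)(CC)CC)C(=O)OC
F8 | step 13 | (1S,4E,6R,8R,10S)-1-acetoxy-8-hydroxy-13-[(triethylsilyl)oxy]germacra-4,7(11)-dien-12,6-olide | O[C@@H]1C[C@H](C)[C@@H](OC(C)=O)CC/C(C)=C/[C@H]2OC(=O)C(CO[Si](CC)(CC)CC)=C12
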